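**Assumption:** atom labels C1–C20 follow prostanoid numbering (C1 = ester carbon, C8 and C12 = ring stereocentres). The target is 4S,8S,12R, with the two carbon chains cis on the ring and the C12 acetate trans to the C8 chain. Chiral catalysts and ligands are bought.

## Retrosynthetic overview

1. Target ⇒ tertiary ring alcohol by O-acetylation at C12.
2. The cyclopentenone, the only ring that is built, comes from an oxa-Piancatelli 4π-electrocyclisation of a 2,5-disubstituted furyl carbinol. This sets C8 and C12 (chain trans to OH).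
3. Furyl carbinol ⇒ furyl ketone ⇒ key C7–C8 bond: the acyl anion (Breslow intermediate) of a 5-octenylfurfural attacks the electrophilic π-allyl-Pd terminus of an enantiopure vinyl epoxide. This gives the 5E alkene and carries C4.
4. Vinyl epoxide ⇒ Shi epoxidation of a dienoate made by Johnson–Claisen rearrangement of divinyl carbinol.
5. Furfural ⇒ C5-lithiation of furfural diethyl acetal and alkylation with (Z)-octenyl bromide. The furan is bought; the cyclopentenone is formed in step 7.

## Route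

Step 1
Reactants: 1 penta-1,4-dien-3-ol; 2 trimethyl orthoacetate
Product: 3 methyl (4E)-hepta-4,6-dienoate
Conditions: 2 (5 equiv), EtCO2H (cat.), 120 °C, MeOH distilled off
Reagents that add atoms: none
Why: Johnson–Claisen orthoester rearrangement, whose chair [3,3] transition state with the vinyl group equatorial gives the 4E alkene.

Step 2
Reactants: 3 methyl (4E)-hepta-4,6-dienoate
Product: 4 methyl 3-[(2S,3S)-3-ethenyloxiran-2-yl]propanoate
Conditions: ent-Shi ketone (L-fructose-derived, 30 mol%), Oxone, K2CO3, Bu4NHSO4, MeCN/DMM/aq. borate buffer pH 10.5, 0 °C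
Reagents that add atoms: Oxone (potassium peroxymonosulfate), [K+].[O-]S(=O)(=O)OO
Why: Shi asymmetric epoxidation, in which the chiral dioxirane attacks only the electron-richer trans-disubstituted alkene of the diene through the spiro transition state and the L-series ketone gives the (S,S) epoxide, fixing the future C4 as S.

Step 3
Reactants: 5 (2Z)-oct-2-en-1-ol
Product: 6 (2Z)-1-bromooct-2-ene
Conditions: PBr3 (0.4 equiv), Et2O, −20 → 0 °C
Reagents that add atoms: phosphorus tribromide, BrP(Br)Br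
Why: SN2 displacement of the bromophosphite at the primary allylic carbon at low temperature, which keeps the Z alkene.

Step 4
Reactants: 7 2-(diethoxymethyl)furan; 6 (2Z)-1-bromooct-2-ene
Product: 10 5-[(2Z)-oct-2-en-1-yl]furan-2-carbaldehyde, via [5-(diethoxymethyl)furan-2-yl]lithium 8 (not isolated), via 2-(diethoxymethyl)-5-[(2Z)-oct-2-en-1-yl]furan 9 (not isolated)
Conditions: n-BuLi, THF, −78 → 0 °C; 6, −78 °C → rt; then 1 M HCl, THF, rt
Reagents that add atoms: water, O
Why: α-lithiation of the furan at C5, SN2 alkylation by the primary allylic bromide with the Z alkene retained, then acetal hydrolysis.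

Step 5
Reactants: 10 5-[(2Z)-oct-2-en-1-yl]furan-2-carbaldehyde; 4 methyl 3-[(2S,3S)-3-ethenyloxiran-2-yl]propanoate
Product: 12 methyl (4S,5E)-4-(acetyloxy)-8-{5-[(2Z)-oct-2-en-1-yl]furan-2-yl}-8-oxooct-5-enoate, via methyl (4S,5E)-4-hydroxy-8-{5-[(2Z)-oct-2-en-1-yl]furan-2-yl}-8-oxooct-5-enoate 11 (not isolated)
Conditions: Pd2(dba)3 (2.5 mol%), dppf (6 mol%), N-(2,6-diisopropylphenyl)thiazolium salt (10 mol%), toluene, 50 °C; short SiO2 plug; then Ac2O, pyridine, DMAP (cat.), CH2Cl2, 0 °C
Reagents that add atoms: acetic anhydride, CC(=O)OC(C)=O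
Why: Proposed new method: an umpolung Tsuji–Trost acylation in which Pd(0) opens the vinyl epoxide to a zwitterionic syn-π-allyl/alkoxide, the alkoxide frees the carbene, and the Breslow intermediate of the furfural (an acyl anion at the future C8) attacks the unhindered allyl terminus C7 to give the E alkene while the C4–O bond and its S configuration stay untouched; the closest known reaction is the synergistic NHC/Pd allylic acylation of aryl aldehydes with allylic carbonates, and the acetylation of the crude alcohol (after removal of Pd) blocks lactonisation of the γ-hydroxy ester.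

Step 6
Reactants: 12 methyl (4S,5E)-4-(acetyloxy)-8-{5-[(2Z)-oct-2-en-1-yl]furan-2-yl}-8-oxooct-5-enoate
Product: 13 methyl (4S,5E)-4-(acetyloxy)-8-hydroxy-8-{5-[(2Z)-oct-2-en-1-yl]furan-2-yl}oct-5-enoate (both C8 epimers)
Conditions: NaBH4, CeCl3·7H2O, MeOH, −40 °C
Reagents that add atoms: none
Why: Luche 1,2-reduction of the ketone under near-neutral conditions that spare the ester, the acetate and the base-sensitive β,γ-enone; the carbinol forms as both epimers, which is harmless because it is ionised in step 7.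

Step 7
Reactants: 13 methyl (4S,5E)-4-(acetyloxy)-8-hydroxy-8-{5-[(2Z)-oct-2-en-1-yl]furan-2-yl}oct-5-enoate
Product: 14 methyl (4S,5E)-4-(acetyloxy)-7-{(1S,2R)-2-hydroxy-2-[(2Z)-oct-2-en-1-yl]-5-oxocyclopent-3-en-1-yl}hept-5-enoate
Conditions: chiral BINOL N-triflylphosphoramide (TRIP type, 10 mol%; antipode fixed by a first run), H2O (5 equiv), CHCl3, 40 °C
Reagents that add atoms: water, O
Why: Proposed new method: an oxa-Piancatelli rearrangement under chiral Brønsted acid control, in which the acid ionises the furfuryl alcohol, water adds at the octenyl-bearing furan carbon, ring opening gives a hydroxy-pentadienyl cation paired with the chiral anion, and conrotatory 4π closure with chain and OH both rotating outward sets C8 and C12 trans in one event; the closest known reactions are the racemic Piancatelli rearrangement of 5-alkyl-2-furyl homoallyl carbinols (rethrolone route) and the chiral-acid-catalysed aza-Piancatelli and Nazarov cyclisations.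

Step 8
Reactants: 14 methyl (4S,5E)-4-(acetyloxy)-7-{(1S,2R)-2-hydroxy-2-[(2Z)-oct-2-en-1-yl]-5-oxocyclopent-3-en-1-yl}hept-5-enoate
Product: 15 methyl (4S,5E)-4-(acetyloxy)-7-{(1S,2R)-2-(acetyloxy)-2-[(2Z)-oct-2-en-1-yl]-5-oxocyclopent-3-en-1-yl}hept-5-enoate
Conditions: Ac2O, Sc(OTf)3 (2 mol%), MeCN, −20 °C
Reagents that add atoms: acetic anhydride, CC(=O)OC(C)=O
Why: Lewis-acid-catalysed acylation of the tertiary alcohol without base, so the C8–H next to the β-acyloxy ketone is not exposed to epimerisation, E1cB loss of acetate or retro-aldol opening, and ionisation at C12 is disfavoured because the cation would sit γ to the enone carbonyl.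

## Compound list

1 | penta-1,4-dien-3-ol | C=CC(O)C=C | starting material
2 | trimethyl orthoacetate | CC(OC)(OC)OC | starting material
3 | methyl (4E)-hepta-4,6-dienoate | COC(=O)CC/C=C/C=C | intermediate
4 | methyl 3-[(2S,3S)-3-ethenyloxiran-2-yl]propanoate | COC(=O)CC[C@@H]1O[C@H]1C=C | intermediate
5 | (2Z)-oct-2-en-1-ol | CCCCC/C=C\CO | starting material
6 | (2Z)-1-bromooct-2-ene | CCCCC/C=C\CBr | intermediate
7 | 2-(diethoxymethyl)furan | CCOC(OCC)c1ccco1 | starting material
8 | [5-(diethoxymethyl)furan-2-yl]lithium | [Li]c1ccc(C(OCC)OCC)o1 | intermediate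
9 | 2-(diethoxymethyl)-5-[(2Z)-oct-2-en-1-yl]furan | CCCCC/C=C\Cc1ccc(C(OCC)OCC)o1 | intermediate
10 | 5-[(2Z)-oct-2-en-1-yl]furan-2-carbaldehyde | CCCCC/C=C\Cc1ccc(C=O)o1 | intermediate
11 | methyl (4S,5E)-4-hydroxy-8-{5-[(2Z)-oct-2-en-1-yl]furan-2-yl}-8-oxooct-5-enoate | CCCCC/C=C\Cc1ccc(o1)C(=O)C/C=C/[C@@H](O)CCC(=O)OC | intermediate
12 | methyl (4S,5E)-4-(acetyloxy)-8-{5-[(2Z)-oct-2-en-1-yl]furan-2-yl}-8-oxooct-5-enoate | CCCCC/C=C\Cc1ccc(o1)C(=O)C/C=C/[C@@H](OC(C)=O)CCC(=O)OC | intermediate
13 | methyl (4S,5E)-4-(acetyloxy)-8-hydroxy-8-{5-[(2Z)-oct-2-en-1-yl]furan-2-yl}oct-5-enoate (C8 epimers) | CCCCC/C=C\Cc1ccc(o1)C(O)C/C=C/[C@@H](OC(C)=O)CCC(=O)OC | intermediate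
14 | methyl (4S,5E)-4-(acetyloxy)-7-{(1S,2R)-2-hydroxy-2-[(2Z)-oct-2-en-1-yl]-5-oxocyclopent-3-en-1-yl}hept-5-enoate | CCCCC/C=C\C[C@@]1(O)C=CC(=O)[C@H]1C/C=C/[C@H](CCC(=O)OC)OC(C)=O | intermediate
15 | methyl (4S,5E)-4-(acetyloxy)-7-{(1S,2R)-2-(acetyloxy)-2-[(2Z)-oct-2-en-1-yl]-5-oxocyclopent-3-en-1-yl}hept-5-enoate | CCCCC/C=C\C[C@@]1(OC(C)=O)C=CC(=O)[C@H]1C/C=C/[C@H](CCC(=O)OC)OC(C)=O | target

## Step count and risks

Total step count: 8 (steps 4 and 5 are telescoped).
Longest linear sequence: 6 steps (5 → 6 → 10 → 12 → 13 → 14 → 15; the branch 1 → 3 → 4 → 12 → 15 is also 6).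

**Step 5 (key coupling).** The carbene and Pd can poison each other. The alkoxide/π-allyl zwitterion can add to the aldehyde to give a vinyl dioxolane. The carbene can catalyse lactonisation of 11. The fallback sets out from 4 (with 10) and comes back at 12. The epoxide is acetolysed with Ac2O and catalytic Bu4NOAc at 90 °C to methyl (4S,5R)-4,5-bis(acetyloxy)hept-6-enoate F1, accompanied by its allylic isomer methyl (4S,5E)-4,7-bis(acetyloxy)hept-5-enoate F2. Both ionise with Pd(0) to the same 4-acetoxy π-allyl complex, so the mixture is used as such. It is coupled with 10 by the established NHC/Pd allylic acylation of an allylic ester (thiazolium salt, Pd/dppf, K2CO3, toluene), which gives 12 directly. No alkoxide is ever present and C4 already carries its acetate.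

**Step 7 (ring formation).** Enantio-induction by the chiral acid is unproven for water as the nucleophile. The trans selectivity at a fully substituted furan carbon may be incomplete. The furfuryl cation can lose a C7 proton to give a furyl diene. The fallback sets out from 13 and comes back at 14. The rearrangement is run without stereo-induction (Dy(OTf)3 10 mol%, MeCN/H2O, 80 °C). This gives 14 together with its ring diastereomer methyl (4S,5E)-4-(acetyloxy)-7-{(1R,2S)-2-hydroxy-2-[(2Z)-oct-2-en-1-yl]-5-oxocyclopent-3-en-1-yl}hept-5-enoate F3 in about 1:1 ratio. Because C4 is fixed, the two are diastereomers, and 14 is obtained by preparative HPLC, at the cost of half the material.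

**Step 8 (tertiary acetylation).** The hindered alcohol may react slowly, and the β-acyloxy ketone with its acidic C8–H can epimerise or lose acetate. The fallback sets out from 14 and comes back at 15, and removes the ketone for the duration of the acylation.
- Luche reduction (NaBH4, CeCl3, MeOH, −40 °C) gives the allylic diol methyl (4S,5E)-4-(acetyloxy)-7-{(1R,2R)-2,5-dihydroxy-2-[(2Z)-oct-2-en-1-yl]cyclopent-3-en-1-yl}hept-5-enoate F4 (C5 epimers of the ring).
- TESCl and imidazole silylate only the secondary hydroxyl to give methyl (4S,5E)-4-(acetyloxy)-7-{(1R,2R)-2-hydroxy-2-[(2Z)-oct-2-en-1-yl]-5-[(triethylsilyl)oxy]cyclopent-3-en-1-yl}hept-5-enoate F5.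
- With no enolisable ketone left, forcing basic acetylation (Ac2O, DMAP, Et3N, rt) gives methyl (4S,5E)-4-(acetyloxy)-7-{(1R,2R)-2-(acetyloxy)-2-[(2Z)-oct-2-en-1-yl]-5-[(triethylsilyl)oxy]cyclopent-3-en-1-yl}hept-5-enoate F6.
- AcOH/THF/H2O frees the secondary alcohol to give methyl (4S,5E)-4-(acetyloxy)-7-{(1R,2R)-2-(acetyloxy)-5-hydroxy-2-[(2Z)-oct-2-en-1-yl]cyclopent-3-en-1-yl}hept-5-enoate F7.
- Dess–Martin periodinane (NaHCO3 buffer, CH2Cl2) restores the enone and gives 15.

## Further compounds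

F1 | step 5 | methyl (4S,5R)-4,5-bis(acetyloxy)hept-6-enoate | COC(=O)CC[C@H](OC(C)=O)[C@H](OC(C)=O)C=C
F2 | step 5 | methyl (4S,5E)-4,7-bis(acetyloxy)hept-5-enoate | COC(=O)CC[C@H](OC(C)=O)/C=C/COC(C)=O
F3 | step 7 | methyl (4S,5E)-4-(acetyloxy)-7-{(1R,2S)-2-hydroxy-2-[(2Z)-oct-2-en-1-yl]-5-oxocyclopent-3-en-1-yl}hept-5-enoate | CCCCC/C=C\C[C@]1(O)C=CC(=O)[C@@H]1C/C=C/[C@H](CCC(=O)OC)OC(C)=O
F4 | step 8 | methyl (4S,5E)-4-(acetyloxy)-7-{(1R,2R)-2,5-dihydroxy-2-[(2Z)-oct-2-en-1-yl]cyclopent-3-en-1-yl}hept-5-enoate | CCCCC/C=C\C[C@@]1(O)C=CC(O)[C@H]1C/C=C/[C@H](CCC(=O)OC)OC(C)=O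
F5 | step 8 | methyl (4S,5E)-4-(acetyloxy)-7-{(1R,2R)-2-hydroxy-2-[(2Z)-oct-2-en-1-yl]-5-[(triethylsilyl)oxy]cyclopent-3-en-1-yl}hept-5-enoate | CCCCC/C=C\C[C@@]1(O)C=CC(O[Si](CC)(CC)CC)[C@H]1C/C=C/[C@H](CCC(=O)OC)OC(C)=O
F6 | step 8 | methyl (4S,5E)-4-(acetyloxy)-7-{(1R,2R)-2-(acetyloxy)-2-[(2Z)-oct-2-en-1-yl]-5-[(triethylsilyl)oxy]cyclopent-3-en-1-yl}hept-5-enoate | CCCCC/C=C\C[C@@]1(OC(C)=O)C=CC(O[Si](CC)(CC)CC)[C@H]1C/C=C/[C@H](CCC(=O)OC)OC(C)=O
F7 | step 8 | methyl (4S,5E)-4-(acetyloxy)-7-{(1R,2R)-2-(acetyloxy)-5-hydroxy-2-[(2Z)-oct-2-en-1-yl]cyclopent-3-en-1-yl}hept-5-enoate | CCCCC/C=C\C[C@@]1(OC(C)=O)C=CC(O)[C@H]1C/C=C/[C@H](CCC(=O)OC)OC(C)=O
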